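Ring B carries four adjacent oxygenated carbons (C6', C1', C2', C3'), which are taken from the four carbons of squaric acid; C4' and C5' with the prenyl chain come from an (E)-1,4-dienyl unit. The precursor is a 4-dienyl-4-hydroxycyclobutenone that already bears the ring A aryloxy group next to its carbonyl and an isopropoxy group next to its carbinol. Heating opens it to a dienylketene, and 6π closure forms the C5'–C6' bond and ring B as a hydroquinone in one operation, leaving all four oxygens differentiated. The precursor is assembled from an aryl isopropyl squarate and a dienyllithium; double O-methylation and removal of three isopropyl groups complete the route.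

Key step: step 8

Assumption: ring A is the benzoate ring and ring B is numbered from the ether carbon C1' round to C6'; the carbinol centre of the cyclobutenone is racemic and is destroyed on aromatisation, so the achiral target needs no stereocontrol.
Structure check: in compound 14 the ring carbonyl is bonded to the aryloxy-bearing carbon and the carbinol to the isopropoxy-bearing carbon. This is the only arrangement that maps OAr onto C1', OiPr onto C2' and the two free hydroxyls onto C3' and C6', so the precursor and product skeletons are used unchanged.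

Step 1
Reactants: 1 methyl 2,4,6-trihydroxybenzoate
Product: 2 methyl 2-hydroxy-4,6-diisopropoxybenzoate
Conditions: 2-bromopropane (2.3 equiv), K2CO3, DMF, 50 °C
Reagents that add atoms: 2-bromopropane, CC(C)Br
Why: Williamson etherification: the para hydroxyl and one of the two equivalent ortho hydroxyls are alkylated, while the remaining ortho hydroxyl is tied up in a hydrogen bond to the ester carbonyl and is too poor a nucleophile for the sluggish secondary bromide, so the reaction should stop at the mono-phenol.

Step 2
Reactants: 3 squaric acid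
Product: 4 squaryl dichloride (3,4-dichlorocyclobut-3-ene-1,2-dione)
Conditions: (COCl)2 (2.2 equiv), DMF (cat.), CH2Cl2, reflux
Reagents that add atoms: oxalyl chloride, O=C(Cl)C(=O)Cl
Why: Chlorodehydroxylation of a vinylogous carboxylic acid through the Vilsmeier reagent formed from (COCl)2 and DMF, the standard access to squaryl dichloride.

Step 3
Reactants: 4 squaryl dichloride
Product: 5 3-chloro-4-isopropoxycyclobut-3-ene-1,2-dione
Conditions: i-PrOH (1.0 equiv), CH2Cl2, 0 °C to rt
Reagents that add atoms: propan-2-ol, CC(C)O
Why: Vinylogous acyl substitution (addition–elimination) by one equivalent of alcohol; the first isopropoxy group donates into the remaining chloro-enone and slows the second substitution, so the ester chloride should be the main product.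

Step 4
Reactants: 2 methyl 2-hydroxy-4,6-diisopropoxybenzoate; 5 3-chloro-4-isopropoxycyclobut-3-ene-1,2-dione
Product: 7 methyl 2-[(2-isopropoxy-3,4-dioxocyclobut-1-enyl)oxy]-4,6-diisopropoxybenzoate, via sodium aryloxide 6 (not isolated)
Conditions: NaH, THF, 0 °C; then 5, −78 to 0 °C
Reagents that add atoms: none
Why: Vinylogous acyl substitution: the aryloxide adds to the chlorine-bearing ring carbon of 5 and expels chloride, so the crowded aryl–O bond is formed at an acyl-like sp2 carbon instead of by arylation of a hindered phenol, and the hard oxygen terminus should outrun the ring carbons for this hard electrophile at low temperature.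

Step 5
Reactants: 8 prenyl bromide (1-bromo-3-methylbut-2-ene); 9 ethynylmagnesium bromide
Product: 10 5-methylhex-4-en-1-yne
Conditions: 9 (excess), CuCl (5 mol %), THF, 0 °C to rt
Reagents that add atoms: none
Why: CuCl-catalysed cross-coupling of an alkynyl Grignard reagent with an allylic bromide, which should occur at the unhindered primary carbon of the prenyl unit and give the linear skipped enyne (excess Grignard reagent suppresses double alkylation).

Step 6
Reactants: 10 5-methylhex-4-en-1-yne
Product: 12 (E)-1-iodo-5-methylhexa-1,4-diene, via alkenylzirconocene chloride 11 (not isolated)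
Conditions: Cp2Zr(H)Cl, THF, rt; then I2, 0 °C
Reagents that add atoms: iodine, II
Why: Hydrozirconation with Cp2Zr(H)Cl is a syn, anti-Markovnikov addition that selects the terminal alkyne over the trisubstituted alkene, and iodinolysis of the C–Zr bond proceeds with retention, which sets the (E)-geometry of the vinyl iodide.

Step 7
Reactants: 12 (E)-1-iodo-5-methylhexa-1,4-diene; 7 methyl 2-[(2-isopropoxy-3,4-dioxocyclobut-1-enyl)oxy]-4,6-diisopropoxybenzoate
Product: 14 methyl 2-{[3-hydroxy-3-((E)-5-methylhexa-1,4-dienyl)-2-isopropoxy-4-oxocyclobut-1-enyl]oxy}-4,6-diisopropoxybenzoate (racemic at the carbinol carbon), via dienyllithium 13 (not isolated)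
Conditions: t-BuLi (2 equiv), Et2O, −78 °C; then added to 7, THF, −78 °C; aq NH4Cl, −78 °C
Reagents that add atoms: none
Why: Iodine–lithium exchange with retention of the alkene geometry, then 1,2-addition of the alkenyllithium to the squarate: the carbonyl bonded to the isopropoxy-bearing carbon is conjugated only with the weakly donating aryloxy group and lies away from that bulky group, so it should be the more electrophilic and more accessible one, which places the carbinol next to C–OiPr; the new carbinol centre is racemic and is erased in step 8.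

Step 8
Reactants: 14 methyl 2-{[3-hydroxy-3-((E)-5-methylhexa-1,4-dienyl)-2-isopropoxy-4-oxocyclobut-1-enyl]oxy}-4,6-diisopropoxybenzoate
Product: 17 methyl 2-[3,6-dihydroxy-2-isopropoxy-5-(3-methylbut-2-enyl)phenoxy]-4,6-diisopropoxybenzoate, via dienylketene 15 (not isolated), via cyclohexadienone 16 (not isolated)
Conditions: PhMe (degassed), 110 °C, Ar; aq Na2S2O4 wash
Reagents that add atoms: none
Why: Thermal 4π conrotatory opening of the cyclobutenone breaks the C(=O)–C(OH) bond and gives dienylketene 15, in which the electron-donating hydroxyl rotates outward and the dienyl group therefore inward, next to the ketene. The ketene carbon (future C6') then bonds to the alkene carbon that carries the CH2CH=CMe2 chain (future C5') in a thermal, disrotatory 6π electrocyclisation, which closes ring B as cyclohexa-2,4-dienone 16; enolisation of 16 gives hydroquinone 17. The closest known reaction type is the Moore rearrangement of squarate-derived 4-alkenyl-4-hydroxycyclobutenones to hydroquinones, here applied to an aryloxy-substituted member. No stereocentre results: the racemic carbinol carbon becomes the sp2 carbon C3' and the transient C5' centre of 16 is lost on aromatisation. The selectivity needed is torquoselectivity (hydroxyl out, alkenyl in), secured by the donor hydroxyl on the breaking bond, while the placement of OAr at C1' and OiPr at C2' is already fixed by the constitution of 14. The step exploits the four contiguous oxygenated carbons C6', C1', C2', C3' of ring B, which are the four squarate carbons, and it is an isomerisation in which every atom of 14 is kept.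

Step 9
Reactants: 17 methyl 2-[3,6-dihydroxy-2-isopropoxy-5-(3-methylbut-2-enyl)phenoxy]-4,6-diisopropoxybenzoate
Product: 18 methyl 2-[2-isopropoxy-3,6-dimethoxy-5-(3-methylbut-2-enyl)phenoxy]-4,6-diisopropoxybenzoate
Conditions: MeI (excess), K2CO3, acetone (degassed), 45 °C, Ar
Reagents that add atoms: iodomethane, CI
Why: Double Williamson O-methylation of the two hydroquinone hydroxyls, run under argon because a hydroquinone phenolate is readily oxidised to the quinone; the isopropyl ethers, the ester and the prenyl group are inert, and intermolecular methylation should outrun attack of the C6' phenolate on the hindered ring A ester.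

Step 10
Reactants: 18 methyl 2-[2-isopropoxy-3,6-dimethoxy-5-(3-methylbut-2-enyl)phenoxy]-4,6-diisopropoxybenzoate
Product: 19 methyl 2-[2-hydroxy-3,6-dimethoxy-5-(3-methylbut-2-enyl)phenoxy]-4,6-dihydroxybenzoate
Conditions: BCl3 (6 equiv), CH2Cl2, −78 °C; then H2O, −78 °C to rt
Reagents that add atoms: none
Why: Lewis-acid ether cleavage: BCl3 complexes the ether oxygens and the secondary isopropyl groups depart as 2-chloropropane much faster than primary methyl groups at −78 °C, so all three isopropyl ethers should fall while both methoxyls, the methyl ester and the prenyl group (no free hydroxyl ortho to it, hence no chroman formation) remain.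

Compound list
1 | methyl 2,4,6-trihydroxybenzoate | COC(=O)c1c(O)cc(O)cc1O | starting material
2 | methyl 2-hydroxy-4,6-diisopropoxybenzoate | COC(=O)c1c(O)cc(OC(C)C)cc1OC(C)C | intermediate
3 | squaric acid (3,4-dihydroxycyclobut-3-ene-1,2-dione) | O=C1C(O)=C(O)C1=O | starting material
4 | squaryl dichloride (3,4-dichlorocyclobut-3-ene-1,2-dione) | O=C1C(Cl)=C(Cl)C1=O | intermediate
5 | 3-chloro-4-isopropoxycyclobut-3-ene-1,2-dione | CC(C)OC1=C(Cl)C(=O)C1=O | intermediate
6 | sodium 3,5-diisopropoxy-2-(methoxycarbonyl)phenolate (sodium aryloxide of 2) | [Na+].COC(=O)c1c([O-])cc(OC(C)C)cc1OC(C)C | intermediate (not isolated)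
7 | methyl 2-[(2-isopropoxy-3,4-dioxocyclobut-1-enyl)oxy]-4,6-diisopropoxybenzoate | COC(=O)c1c(OC(C)C)cc(OC(C)C)cc1OC1=C(OC(C)C)C(=O)C1=O | intermediate
8 | prenyl bromide (1-bromo-3-methylbut-2-ene) | CC(C)=CCBr | starting material
9 | ethynylmagnesium bromide | C#C[Mg]Br | starting material
10 | 5-methylhex-4-en-1-yne | CC(C)=CCC#C | intermediate
11 | chloro[(E)-5-methylhexa-1,4-dienyl]zirconocene | CC(C)=CC/C=C/[Zr](Cl)(C1C=CC=C1)C1C=CC=C1 | intermediate (not isolated)
12 | (E)-1-iodo-5-methylhexa-1,4-diene | CC(C)=CC/C=C/I | intermediate
13 | (E)-5-methylhexa-1,4-dienyllithium | [Li]/C=C/CC=C(C)C | intermediate (not isolated)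
14 | methyl 2-{[3-hydroxy-3-((E)-5-methylhexa-1,4-dienyl)-2-isopropoxy-4-oxocyclobut-1-enyl]oxy}-4,6-diisopropoxybenzoate (racemic carbinol) | COC(=O)c1c(OC(C)C)cc(OC(C)C)cc1OC1=C(OC(C)C)C(O)(/C=C/CC=C(C)C)C1=O | intermediate
15 | methyl 2-{[(3Z,5E)-4-hydroxy-3-isopropoxy-9-methyl-1-oxodeca-1,3,5,8-tetraen-2-yl]oxy}-4,6-diisopropoxybenzoate (dienylketene, dienyl group cis to the ketene-bearing carbon) | COC(=O)c1c(OC(C)C)cc(OC(C)C)cc1OC(=C=O)/C(OC(C)C)=C(/O)\C=C\CC=C(C)C | intermediate (not isolated)
16 | methyl 2-{[3-hydroxy-2-isopropoxy-5-(3-methylbut-2-enyl)-6-oxocyclohexa-1,3-dienyl]oxy}-4,6-diisopropoxybenzoate (racemic at C5 of the dienone) | COC(=O)c1c(OC(C)C)cc(OC(C)C)cc1OC1=C(OC(C)C)C(O)=CC(CC=C(C)C)C1=O | intermediate (not isolated)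
17 | methyl 2-[3,6-dihydroxy-2-isopropoxy-5-(3-methylbut-2-enyl)phenoxy]-4,6-diisopropoxybenzoate | COC(=O)c1c(OC(C)C)cc(OC(C)C)cc1Oc1c(OC(C)C)c(O)cc(CC=C(C)C)c1O | intermediate
18 | methyl 2-[2-isopropoxy-3,6-dimethoxy-5-(3-methylbut-2-enyl)phenoxy]-4,6-diisopropoxybenzoate | COC(=O)c1c(OC(C)C)cc(OC(C)C)cc1Oc1c(OC(C)C)c(OC)cc(CC=C(C)C)c1OC | intermediate
19 | methyl 2-[2-hydroxy-3,6-dimethoxy-5-(3-methylbut-2-enyl)phenoxy]-4,6-dihydroxybenzoate | COC(=O)c1c(O)cc(O)cc1Oc1c(O)c(OC)cc(CC=C(C)C)c1OC | target

Total step count: 10 steps.
Longest linear sequence: 7 steps (steps 2, 3, 4, 7, 8, 9 and 10, from squaric acid).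

Steps most likely to fail

Step 8. The ketene may be intercepted before it cyclises: if the free tertiary hydroxyl turns inward it can add to the ketene carbon (lactonisation instead of 6π closure), and the free hydroquinone can be oxidised by traces of air during heating. The fallback sets out from 14 and comes back at 17, and it caps the carbinol first. Silylation of 14 (TMSCl, Et3N, cat. DMAP, CH2Cl2, 0 °C) should give the trimethylsilyl ether F1. On heating in degassed toluene, F1 should open to the silyloxy dienylketene F2, close to the silyloxy cyclohexadienone F3 and enolise to the mono-silylated hydroquinone F4. This is a known variant of the same rearrangement in which no hydroxyl is available to trap the ketene and the product is shielded from oxidation. TBAF buffered with AcOH (THF, 0 °C) should then free 17.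

Step 7. The organolithium may add at the wrong site. It could attack the aryloxy-bearing ring carbon with loss of the aryloxide, the carbonyl next to that carbon (which would later misplace the prenyl group), or the benzoate. Metalation of the doubly allylic CH2 during the exchange is a further loss channel. The fallback sets out from 10 and 7 and comes back at 17, and it replaces the alkenyllithium by a small, less basic acetylide, a nucleophile known to add cleanly in 1,2 fashion to squarates; the same electronic preference governs which carbonyl it chooses. Deprotonation of 10 (n-BuLi, THF, −78 °C) should give the lithium acetylide F5, which adds to 7 to give, after NH4Cl quench, the alkynyl carbinol F6. Semi-hydrogenation (H2, Pd on CaCO3 poisoned with Pb(OAc)2, quinoline, EtOAc) should give the (Z)-dienyl carbinol F7. Heating F7 as in step 8 should open it to the (Z)-configured dienylketene F8, which closes to the same dienone 16 and gives 17, because the alkene geometry is erased on aromatisation.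

Step 4. Substitution may be slow: the aryloxide oxygen is chelated and flanked by the ortho ester, and the chlorine-bearing carbon of 5 is deactivated by the isopropoxy group. Attack through the electron-rich ring carbons or hydrolysis of the chloride could then compete. The fallback sets out from 4 and 6 and comes back at 7, and it reverses the order of the two substitutions. Aryloxide 6 (from 2 and NaH) is added slowly to an excess of the far more electrophilic dichloride 4 (THF, −78 °C) to give the aryl squaryl chloride F9. The remaining chloride is then displaced by propan-2-ol (CH2Cl2, 0 °C to rt) to give 7.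

Further compounds
F1 | step 8 | methyl 2-{[2-isopropoxy-3-((E)-5-methylhexa-1,4-dienyl)-4-oxo-3-(trimethylsilyloxy)cyclobut-1-enyl]oxy}-4,6-diisopropoxybenzoate (racemic) | COC(=O)c1c(OC(C)C)cc(OC(C)C)cc1OC1=C(OC(C)C)C(O[Si](C)(C)C)(/C=C/CC=C(C)C)C1=O
F2 | step 8 | methyl 2-{[(3Z,5E)-3-isopropoxy-9-methyl-1-oxo-4-(trimethylsilyloxy)deca-1,3,5,8-tetraen-2-yl]oxy}-4,6-diisopropoxybenzoate | COC(=O)c1c(OC(C)C)cc(OC(C)C)cc1OC(=C=O)/C(OC(C)C)=C(/O[Si](C)(C)C)\C=C\CC=C(C)C
F3 | step 8 | methyl 2-{[2-isopropoxy-5-(3-methylbut-2-enyl)-6-oxo-3-(trimethylsilyloxy)cyclohexa-1,3-dienyl]oxy}-4,6-diisopropoxybenzoate (racemic) | COC(=O)c1c(OC(C)C)cc(OC(C)C)cc1OC1=C(OC(C)C)C(O[Si](C)(C)C)=CC(CC=C(C)C)C1=O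
F4 | step 8 | methyl 2-[6-hydroxy-2-isopropoxy-5-(3-methylbut-2-enyl)-3-(trimethylsilyloxy)phenoxy]-4,6-diisopropoxybenzoate | COC(=O)c1c(OC(C)C)cc(OC(C)C)cc1Oc1c(OC(C)C)c(O[Si](C)(C)C)cc(CC=C(C)C)c1O
F5 | step 7 | (5-methylhex-4-en-1-ynyl)lithium | [Li]C#CCC=C(C)C
F6 | step 7 | methyl 2-{[3-hydroxy-2-isopropoxy-3-(5-methylhex-4-en-1-ynyl)-4-oxocyclobut-1-enyl]oxy}-4,6-diisopropoxybenzoate (racemic) | COC(=O)c1c(OC(C)C)cc(OC(C)C)cc1OC1=C(OC(C)C)C(O)(C#CCC=C(C)C)C1=O
F7 | step 7 | methyl 2-{[3-hydroxy-3-((Z)-5-methylhexa-1,4-dienyl)-2-isopropoxy-4-oxocyclobut-1-enyl]oxy}-4,6-diisopropoxybenzoate (racemic) | COC(=O)c1c(OC(C)C)cc(OC(C)C)cc1OC1=C(OC(C)C)C(O)(/C=C\CC=C(C)C)C1=O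
F8 | step 7 | methyl 2-{[(3Z,5Z)-4-hydroxy-3-isopropoxy-9-methyl-1-oxodeca-1,3,5,8-tetraen-2-yl]oxy}-4,6-diisopropoxybenzoate | COC(=O)c1c(OC(C)C)cc(OC(C)C)cc1OC(=C=O)/C(OC(C)C)=C(/O)\C=C/CC=C(C)C
F9 | step 4 | methyl 2-[(2-chloro-3,4-dioxocyclobut-1-enyl)oxy]-4,6-diisopropoxybenzoate | COC(=O)c1c(OC(C)C)cc(OC(C)C)cc1OC1=C(Cl)C(=O)C1=O
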